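Read the links of the autumn run, whose charges are alpha's, as a falling curve.

| setting | autumn | midnight | winter | spring | zeta | theta | alpha |
|---|---|---|---|---|---|---|---|
| first end groups | 29 mM | 19 mM | 44 mM | 29 mM | 29 mM | 29 mM (fed, over 50 s) | 29 mM |
| second end groups | 26.1 mM | 26.1 mM | 26.1 mM | 26.1 mM | 26.1 mM (fed, over 50 s) | 26.1 mM | 26.1 mM |
| one-sided end groups | 1.45 mM | 1.45 mM | 1.45 mM | 2.9 mM | 1.45 mM | 1.45 mM | 1.45 mM |
| remark | run made earlier | run made earlier | run made earlier | run made earlier | all else is in the flask from the start; the feed brings no volume worth counting | all else is in the flask from the start; the feed brings no volume worth counting | everything together at the start |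
| time |  |  |  |  | 4.0 min | 4.0 min | 4.0 min |

| run | time / min | links / % | capped ends / % |
|---|---|---|---|
| autumn | 0.667 | 16.9 | 4.7 |
| autumn | 1.33 | 17.7 | 5.1 |
| autumn | 2.00 | 13.9 | 5.1 |
| autumn | 2.50 | 12.7 | 5.4 |
| autumn | 3.00 | 10.0 | 5.3 |
| autumn | 4.00 | 6.7 | 3.7 |
| midnight | 0.250 | 11.8 | 4.3 |
| midnight | 0.417 | 14.4 | 5.2 |
| midnight | 0.667 | 18.2 | 6.2 |
| midnight | 1.33 | 18.6 | 7.1 |
| midnight | 2.00 | 14.5 | 8.2 |
| midnight | 3.00 | 9.5 | 8.1 |
| winter | 0.200 | 9.7 | 3.2 |
| winter | 0.667 | 16.6 | 3.1 |
| winter | 1.00 | 15.8 | 3.0 |
| winter | 2.00 | 13.5 | 3.0 |
| winter | 2.50 | 11.4 | 3.1 |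
| winter | 3.00 | 9.8 | 3.1 |
| spring | 0.667 | 16.7 | 10.3 |
| spring | 1.33 | 17.1 | 9.8 |
| spring | 2.00 | 13.1 | 9.4 |
| spring | 2.50 | 11.0 | 10.2 |
| spring | 3.00 | 9.4 | 10.6 |

(scatter of a reading: 0.5 percentage points)

- which flask leads in share of links in links plus capped ends ("all alike" within 1.5 percentage points) (zeta / theta / alpha / all alike)
- share of links in links plus capped ends at the end, zeta
- share of links in links plus capped ends at the end, theta
- share of links in links plus capped ends at the end, alpha

From 2.00 min to 4.00 min the autumn links fall from 13.9 % to 6.7 %. That gives a fade rate of 0.365 min⁻¹, the natural logarithm of the ratio of two late readings divided by the time between them. In the spring run capped ends level off near the charge of one-sided end groups, reading 10.6 % at 3.00 min against 10.0 % charged, so alpha should hold 5.00 % of them. With the autumn links read at 4.00 min, the share of links in alpha (its selectivity) comes to 57.3 %.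

In zeta, the links from a portion of second end groups fed late should have less time left to fade. Integrating the exponential fade over the steady feed of 50 s multiplies the links by 1.17. Zeta should therefore end near 7.83 % links and a share of 61.0 %. In theta, second end groups wait for the fed first end groups, so the same factor is taken the other way, as a rough guess: 5.73 % links and a share of 53.4 %.

The forecast also named zeta, with 62 %, 45 % and 59 % for zeta, theta and alpha, and it put theta lower than this reckoning, since “fed first end groups meet dying second end groups”. The flasks give 61.2 % for zeta, 50.1 % for theta and 57.3 % for alpha, so zeta leads, and theta stands 3.3 percentage points below this reckoning.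

    first end groups + second end groups ⇌ links (K = 39.0 L mol⁻¹, k = 0.440 L mol⁻¹ s⁻¹)
    first end groups + one-sided end groups → capped ends (k = 3.20 L mol⁻¹ s⁻¹)
    second end groups → decomposed reagent (k = 0.0210 s⁻¹)

In zeta at 4.00 min, second end groups go to decomposed reagent 1.9 times as fast as the forward step alone takes them into links. Of their charge, 3.9 % is left then, while links stand at 7.88 % of the first end groups charged. Take a flask like zeta with 3.6 mM of one-sided end groups: the same factor 1.17 gives 2.27 mM of links beside capped ends at that charge, so a share of 38.7 %. The computed flask gives 36.9 %.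

The earlier runs and the new flask were generated by integration on assumed constants; noise was put on by code.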